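## Retrosynthetic overview

1. Target 15 ⇐ hydrogenolysis of the four benzyl ethers of the meso tetrabenzyl ether 14.
2. 14 ⇐ double intramolecular oxa-Michael closure of the bis(2'-hydroxychalcone) 11. The two pyranone rings are formed last, one after the other in one pot, under equilibrating base; the C2-symmetric diastereomer 13 that forms alongside is funnelled into 14 in the same flask.
3. 11 ⇐ dehydration and MOM removal from bis-aldol 8 ⇐ key intermolecular double aldol addition of the dienolate of 1,4-diketone 5 to two molecules of aldehyde 6 (both C2–C3 bonds).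
4. 5 ⇐ oxidative enolate homocoupling of acetophenone 3 (the C3–C3' bond) ⇐ 2,4-dihydroxyacetophenone 1. All benzene rings are bought.

Assumption: the target SMILES describes the meso (2S,3R,2'R,3'S) isomer, 2,3-trans in both rings with mirror-image halves, so it is achiral and only relative configuration has to be controlled.

## Route

Step 1
Reactants: 1 1-(2,4-dihydroxyphenyl)ethan-1-one
Product: 2 1-[4-(benzyloxy)-2-hydroxyphenyl]ethan-1-one
Conditions: BnBr (1.05 equiv), K2CO3 (1.2 equiv), acetone, reflux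
Reagents that add atoms: benzyl bromide, BrCc1ccccc1
Why: Williamson etherification in which the 2-OH, hydrogen-bonded to the ketone, is far less nucleophilic, so only the 4-OH is benzylated.

Step 2
Reactants: 2 1-[4-(benzyloxy)-2-hydroxyphenyl]ethan-1-one
Product: 3 1-[4-(benzyloxy)-2-(methoxymethoxy)phenyl]ethan-1-one
Conditions: NaH (1.2 equiv), DMF, 0 °C; MOMCl (1.3 equiv), 0 °C to rt
Reagents that add atoms: chloromethyl methyl ether, COCCl
Why: O-alkylation of the sodium phenoxide masks the acidic phenol as a base-stable MOM acetal so that the ketone can be enolised cleanly in steps 3 and 4.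

Step 3
Reactants: 3 1-[4-(benzyloxy)-2-(methoxymethoxy)phenyl]ethan-1-one (two molecules)
Product: 5 1,4-bis[4-(benzyloxy)-2-(methoxymethoxy)phenyl]butane-1,4-dione, via lithium enolate 4 (not isolated)
Conditions: LiN(i-Pr)2 (1.1 equiv), THF, −78 °C; CuCl2 (1.1 equiv), DMF, −78 °C to rt; aq NH4Cl/NH3 work-up
Reagents that add atoms: none
Why: Oxidative enolate homocoupling, in which CuCl2 (divalent copper) oxidises the enolate by one electron and the α-keto radicals dimerise at carbon; this makes the C3–C3' bond and no stereocentre.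

Step 4 (key step)
Reactants: 5 1,4-bis[4-(benzyloxy)-2-(methoxymethoxy)phenyl]butane-1,4-dione; 6 4-(benzyloxy)benzaldehyde (two molecules)
Product: 8 1,4-bis[4-(benzyloxy)-2-(methoxymethoxy)phenyl]-2,3-bis{[4-(benzyloxy)phenyl](hydroxy)methyl}butane-1,4-dione (mixture of diastereomers), via dilithium dienolate 7 (not isolated)
Conditions: LiN(i-Pr)2 (2.3 equiv), THF, −78 to −40 °C; 6 (2.6 equiv), −78 °C; AcOH, −78 °C; cold work-up, crude used at once
Reagents that add atoms: none
Why: Directed intermolecular aldol addition of the preformed dienolate to a non-enolisable aldehyde at each α-carbon, quenched cold to stop retro-aldol and lactol formation; the four new stereocentres need no control because steps 5 and 7 erase and reset them.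

Step 5
Reactants: 8 the bis-aldol (crude mixture of diastereomers)
Product: 10 (2E,3E)-2,3-bis[4-(benzyloxy)benzylidene]-1,4-bis[4-(benzyloxy)-2-(methoxymethoxy)phenyl]butane-1,4-dione, via bis(methanesulfonate) 9 (not isolated)
Conditions: MsCl (3 equiv), Et3N (6 equiv), CH2Cl2, 0 °C; DBU (3 equiv), 0 °C to rt
Reagents that add atoms: none
Why: Mesylation followed by E1cB elimination across each acidic α-CH gives the conjugated arylidene ketones (alkene geometry is irrelevant later) and leaves no α-hydrogen, so the 1,4-diketone cannot form a furan in the acidic step 6.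

Step 6
Reactants: 10 the MOM-protected bis(arylidene) diketone
Product: 11 (2E,3E)-2,3-bis[4-(benzyloxy)benzylidene]-1,4-bis[4-(benzyloxy)-2-hydroxyphenyl]butane-1,4-dione
Conditions: 3 M aq HCl, MeOH/THF, 45 °C
Reagents that add atoms: none
Why: Acid-catalysed acetal exchange with methanol cleaves the aryl MOM ethers while the benzyl ethers are inert; any ring closure that starts here is harmless because step 7 completes it.

Step 7
Reactants: 11 the bis(2'-hydroxychalcone)
Product: 14 (2S,3R,2'R,3'S)-7,7'-bis(benzyloxy)-2,2'-bis[4-(benzyloxy)phenyl]-[3,3'-bichromane]-4,4'-dione (meso), via monocyclised chalcone-flavanone 12 (not isolated), via C2-symmetric racemic bis-flavanone 13 (not isolated)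
Conditions: NaOAc (5 equiv), EtOH/THF, reflux, N2; then DBU (0.3 equiv), EtOH/THF 4:1, 50 °C to rt, slurry; 14 filtered off; filtrate concentrated and re-slurried with DBU (2–3 cycles)
Reagents that add atoms: none
Why: Two successive 6-endo-trig intramolecular oxa-Michael additions close both rings and reversible C3 enolisation plus retro-Michael opening place the 2-aryl and 3-substituent trans-diequatorial in each ring, while the C2-symmetric trans,trans diastereomer 13 that forms beside 14 re-opens through 12 under DBU and is drained into the centrosymmetric meso 14 as that isomer crystallises (crystallisation-driven equilibration of diastereomers).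

Step 8
Reactants: 14 the meso tetrabenzyl ether
Product: 15 (2S,3R,2'R,3'S)-7,7'-dihydroxy-2,2'-bis(4-hydroxyphenyl)-[3,3'-bichromane]-4,4'-dione (meso, target)
Conditions: H2 (1 atm), 10% Pd/C, THF/MeOH, rt, stopped after uptake of 4 equiv H2
Reagents that add atoms: none
Why: Neutral catalytic hydrogenolysis removes the four benzyl ethers without acid or base, so the epimerisable C2 and C3 centres of both rings are untouched.

## Compound list

1 | 1-(2,4-dihydroxyphenyl)ethan-1-one (2,4-dihydroxyacetophenone) | CC(=O)c1ccc(O)cc1O | starting material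
2 | 1-[4-(benzyloxy)-2-hydroxyphenyl]ethan-1-one | CC(=O)c1ccc(OCc2ccccc2)cc1O | intermediate
3 | 1-[4-(benzyloxy)-2-(methoxymethoxy)phenyl]ethan-1-one | CC(=O)c1ccc(OCc2ccccc2)cc1OCOC | intermediate
4 | lithium 1-[4-(benzyloxy)-2-(methoxymethoxy)phenyl]ethen-1-olate | C=C(O[Li])c1ccc(OCc2ccccc2)cc1OCOC | intermediate (not isolated)
5 | 1,4-bis[4-(benzyloxy)-2-(methoxymethoxy)phenyl]butane-1,4-dione | O=C(CCC(=O)c1ccc(OCc2ccccc2)cc1OCOC)c1ccc(OCc2ccccc2)cc1OCOC | intermediate
6 | 4-(benzyloxy)benzaldehyde | O=Cc1ccc(OCc2ccccc2)cc1 | starting material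
7 | dilithium 1,4-bis[4-(benzyloxy)-2-(methoxymethoxy)phenyl]buta-1,3-diene-1,4-bis(olate) | [Li]OC(=CC=C(O[Li])c1ccc(OCc2ccccc2)cc1OCOC)c1ccc(OCc2ccccc2)cc1OCOC | intermediate (not isolated)
8 | 1,4-bis[4-(benzyloxy)-2-(methoxymethoxy)phenyl]-2,3-bis{[4-(benzyloxy)phenyl](hydroxy)methyl}butane-1,4-dione, diastereomer mixture, stereocentres undefined, used crude | O=C(c1ccc(OCc2ccccc2)cc1OCOC)C(C(O)c1ccc(OCc2ccccc2)cc1)C(C(O)c1ccc(OCc2ccccc2)cc1)C(=O)c1ccc(OCc2ccccc2)cc1OCOC | intermediate
9 | bis(methanesulfonate) of 8, diastereomer mixture | O=C(c1ccc(OCc2ccccc2)cc1OCOC)C(C(OS(C)(=O)=O)c1ccc(OCc2ccccc2)cc1)C(C(OS(C)(=O)=O)c1ccc(OCc2ccccc2)cc1)C(=O)c1ccc(OCc2ccccc2)cc1OCOC | intermediate (not isolated)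
10 | (2E,3E)-2,3-bis[4-(benzyloxy)benzylidene]-1,4-bis[4-(benzyloxy)-2-(methoxymethoxy)phenyl]butane-1,4-dione | O=C(c1ccc(OCc2ccccc2)cc1OCOC)/C(=C/c1ccc(OCc2ccccc2)cc1)/C(=C\c1ccc(OCc2ccccc2)cc1)C(=O)c1ccc(OCc2ccccc2)cc1OCOC | intermediate
11 | (2E,3E)-2,3-bis[4-(benzyloxy)benzylidene]-1,4-bis[4-(benzyloxy)-2-hydroxyphenyl]butane-1,4-dione | O=C(c1ccc(OCc2ccccc2)cc1O)/C(=C/c1ccc(OCc2ccccc2)cc1)/C(=C\c1ccc(OCc2ccccc2)cc1)C(=O)c1ccc(OCc2ccccc2)cc1O | intermediate
12 | 7-(benzyloxy)-2-[4-(benzyloxy)phenyl]-3-{(E)-3-[4-(benzyloxy)-2-hydroxyphenyl]-1-[4-(benzyloxy)phenyl]-3-oxoprop-1-en-2-yl}chroman-4-one, racemic, ring stereocentres still equilibrating | O=C1c2ccc(OCc3ccccc3)cc2OC(c2ccc(OCc3ccccc3)cc2)C1/C(=C\c1ccc(OCc2ccccc2)cc1)C(=O)c1ccc(OCc2ccccc2)cc1O | intermediate (not isolated)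
13 | rac-(2S,3R,2'S,3'R)-7,7'-bis(benzyloxy)-2,2'-bis[4-(benzyloxy)phenyl]-[3,3'-bichromane]-4,4'-dione (C2-symmetric trans,trans diastereomer, one enantiomer drawn) | O=C1c2ccc(OCc3ccccc3)cc2O[C@H](c2ccc(OCc3ccccc3)cc2)[C@H]1[C@H]1C(=O)c2ccc(OCc3ccccc3)cc2O[C@@H]1c1ccc(OCc2ccccc2)cc1 | intermediate (not isolated)
14 | (2S,3R,2'R,3'S)-7,7'-bis(benzyloxy)-2,2'-bis[4-(benzyloxy)phenyl]-[3,3'-bichromane]-4,4'-dione (meso) | O=C1c2ccc(OCc3ccccc3)cc2O[C@H](c2ccc(OCc3ccccc3)cc2)[C@H]1[C@@H]1C(=O)c2ccc(OCc3ccccc3)cc2O[C@H]1c1ccc(OCc2ccccc2)cc1 | intermediate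
15 | (2S,3R,2'R,3'S)-7,7'-dihydroxy-2,2'-bis(4-hydroxyphenyl)-[3,3'-bichromane]-4,4'-dione (meso) | O=C1c2ccc(O)cc2O[C@H](c2ccc(O)cc2)[C@H]1[C@@H]1C(=O)c2ccc(O)cc2O[C@H]1c1ccc(O)cc1 | target

## Step count and risks

Total step count: 8. Longest linear sequence: 8 steps (1 to 15); aldehyde 6 is bought and enters at step 4.

The three steps most likely to fail:

**Step 3 (oxidative enolate coupling; over-oxidation or α-chlorination may cut the yield).** The fallback sets out from 3 and comes back at 5. Enolate 4 is quenched with N-bromosuccinimide in THF at −78 °C to give 2-bromo-1-[4-(benzyloxy)-2-(methoxymethoxy)phenyl]ethan-1-one F1. F1 is then coupled with a second equivalent of 3 using ZnCl2, Et2NH and t-BuOH in toluene at rt. The zinc enolate of 3 is C-alkylated by the bromoketone, so 5 arises by a polar SN2 alkylation instead of a radical dimerisation.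

**Step 4 (double directed aldol; incomplete dienolate formation, mono-addition, retro-aldol, or closure of the γ-hydroxy ketone to a lactol).** The fallback sets out from 5 and comes back at 14. The MOM ethers are removed first (3 M aq HCl, MeOH/THF, rt, short contact time so that the 1,4-diketone does not close to a furan) to give 1,4-bis[4-(benzyloxy)-2-hydroxyphenyl]butane-1,4-dione F2. F2 is heated with aldehyde 6 (2.5 equiv) and pyrrolidine in EtOH. Amine-mediated aldol condensation at each α-methylene is followed in the same flask by oxa-Michael closure of the free phenols. This gives the bis-flavanones 13 and 14 directly. The DBU slurry of step 7 then delivers 14 without passing through 7 to 11.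

**Step 7 (double ring closure and the meso/racemate outcome).** Closure of the twisted α-substituted chalcone units may be slow, and the equilibrium ratio of 14 to 13 in solution is expected to be near 1:1. The step therefore relies on 14 being the less soluble isomer. If 14 does not crystallise selectively, it is removed on silica and the fractions that hold 13 go straight back into the DBU equilibration. 14 is recognised as the diastereomer that gives a single peak on a chiral stationary phase, whereas 13 splits into two. The fallback sets out from 2 and 6 and comes back at 14; it forms the rings before the C3–C3' bond. Claisen–Schmidt condensation of 2 with 6 (KOH, EtOH/THF, rt) gives (E)-1-[4-(benzyloxy)-2-hydroxyphenyl]-3-[4-(benzyloxy)phenyl]prop-2-en-1-one F3. NaOAc in refluxing EtOH closes it to rac-7-(benzyloxy)-2-[4-(benzyloxy)phenyl]chroman-4-one F4. LiN(SiMe3)2 in THF at −78 °C gives lithium 7-(benzyloxy)-2-[4-(benzyloxy)phenyl]-2H-chromen-4-olate F5. CuCl2 in DMF at −78 °C couples two units of F5 at C3. The DBU slurry of step 7 then converts the resulting diastereomers, 13 among them, into crystalline 14.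

## Further compounds

F1 | step 3 | 2-bromo-1-[4-(benzyloxy)-2-(methoxymethoxy)phenyl]ethan-1-one | O=C(CBr)c1ccc(OCc2ccccc2)cc1OCOC
F2 | step 4 | 1,4-bis[4-(benzyloxy)-2-hydroxyphenyl]butane-1,4-dione | O=C(CCC(=O)c1ccc(OCc2ccccc2)cc1O)c1ccc(OCc2ccccc2)cc1O
F3 | step 7 | (E)-1-[4-(benzyloxy)-2-hydroxyphenyl]-3-[4-(benzyloxy)phenyl]prop-2-en-1-one | O=C(/C=C/c1ccc(OCc2ccccc2)cc1)c1ccc(OCc2ccccc2)cc1O
F4 | step 7 | rac-7-(benzyloxy)-2-[4-(benzyloxy)phenyl]chroman-4-one | O=C1CC(c2ccc(OCc3ccccc3)cc2)Oc2cc(OCc3ccccc3)ccc12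
F5 | step 7 | lithium 7-(benzyloxy)-2-[4-(benzyloxy)phenyl]-2H-chromen-4-olate (lithium enolate of the flavanone) | [Li]OC1=CC(c2ccc(OCc3ccccc3)cc2)Oc2cc(OCc3ccccc3)ccc12
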